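Numbering used throughout (germacranolide): C1 ketone, C2/C3 ring CH2, C4(C15 methyl)–C5 epoxide, C6 lactone O–CH, C7=C11 butenolide (C12 carbonyl, C13 CH2OAc), C8 tiglate CH, C9, C10(=C14H2).
Cuts: epoxide oxygen (back to the E C4=C5 alkene), then C2–C3 (ring closure), then C5–C6 (vinylogous aldol with methacrolein), then C8–C9 (allylation by a C9–C10(=C14)–C1–C2 allyl chloride); the butenolide comes from but-2-yne-1,4-diol, a vinyl Grignard reagent and CO2.
Forward order: butenolide ring first, chain joined at C8, then at C6, then the ten-membered carbocycle through C2–C3, epoxide last.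
Enabling feature: C3–C4(C15)–C5 is an allyl unit next to C6, and C2 lies between the C1 ketone and a temporary ester, so an η3-allylpalladium over C3–C5 can be attacked by C2; the η3 species erases the C5 carbinol configuration and the alkene geometry, so every C5 epimer should funnel into the one E C4=C5 ring.
Stereochemistry: C8 from a catalyst-controlled allylation, C6 from a catalyst-controlled vinylogous Mukaiyama aldol, C4/C5 from peripheral epoxidation of the ring E-alkene, tiglate geometry from tigloyl chloride.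
Key step: step 13
Remark: 2-(trimethylsilyl)ethyl acetate, tigloyl chloride and the chiral ligand and Lewis base are taken as purchasable; C1 (in 8–18), C5 (in 16–19) and C2 (in 20, 21) are deliberately left as epimer mixtures because each is erased later, and their SMILES carry no stereo tag.

Step 1
Reactants: 1 but-2-yne-1,4-diol
Product: 2 4-[(tert-butyldimethylsilyl)oxy]but-2-yn-1-ol
Conditions: NaH (1.0 equiv), THF, 0 °C to rt; then TBSCl (1.0 equiv)
Reagents that add atoms: tert-butyldimethylsilyl chloride (CC(C)(C)[Si](C)(C)Cl)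
Why: The sparingly soluble monosodium alkoxide of the symmetric diol should be silylated once only (O-silylation, monoprotection of a symmetric diol).

Step 2
Reactants: 2 4-[(tert-butyldimethylsilyl)oxy]but-2-yn-1-ol
Product: 4 3-{[(tert-butyldimethylsilyl)oxy]methyl}-4-vinylfuran-2(5H)-one, via cyclic alkenylmagnesium alkoxide 3 (not isolated)
Conditions: CH2=CHMgCl (3.5 equiv), THF, reflux; cool to −20 °C, CO2 (gas); then cold 10% aq. citric acid, rt
Reagents that add atoms: vinylmagnesium chloride (C=C[Mg]Cl); carbon dioxide (O=C=O)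
Why: Hydroxyl-directed anti-carbomagnesiation of the propargylic alkoxide puts vinyl on the alkyne carbon next to the carbinol and magnesium on the distal carbon cis to CH2O, so carboxylation and acid lactonisation should give the 3,4-disubstituted butenolide with the tetrasubstituted alkene fixed by the ring.

Step 3
Reactants: 4 3-{[(tert-butyldimethylsilyl)oxy]methyl}-4-vinylfuran-2(5H)-one
Product: 5 4-{[(tert-butyldimethylsilyl)oxy]methyl}-5-oxo-2,5-dihydrofuran-3-carbaldehyde
Conditions: O3, CH2Cl2, −78 °C; then Me2S, −78 °C to rt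
Reagents that add atoms: ozone ([O-][O+]=O)
Why: Ozonolysis should cleave the terminal vinyl group far faster than the tetrasubstituted, electron-poor butenolide alkene, giving the C8 aldehyde.

Step 4
Reactants: 6 2-(trimethylsilyl)ethyl acetate; 7 methacrolein
Product: 8 2-(trimethylsilyl)ethyl 3-hydroxy-4-methylpent-4-enoate (racemic)
Conditions: LiN(iPr)2 (1.05 equiv), THF, −78 °C; 6; then 7; AcOH quench at −78 °C
Reagents that add atoms: none
Why: The lithium ester enolate should add 1,2 to the enal (aldol addition); the carbinol centre (later C1) is racemic on purpose because it becomes the ketone in step 12.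

Step 5
Reactants: 8 2-(trimethylsilyl)ethyl 3-hydroxy-4-methylpent-4-enoate (racemic)
Product: 9 2-(trimethylsilyl)ethyl 4-methyl-3-[(triethylsilyl)oxy]pent-4-enoate (racemic)
Conditions: Et3SiCl, imidazole, CH2Cl2, 0 °C
Reagents that add atoms: chlorotriethylsilane (CC[Si](Cl)(CC)CC)
Why: Imidazole-mediated O-silylation gives a triethylsilyl ether that can later be removed in the presence of the tert-butyldimethylsilyl ether.

Step 6
Reactants: 9 2-(trimethylsilyl)ethyl 4-methyl-3-[(triethylsilyl)oxy]pent-4-enoate (racemic)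
Product: 10 2-(trimethylsilyl)ethyl 4-(chloromethyl)-3-[(triethylsilyl)oxy]pent-4-enoate (racemic)
Conditions: N-chlorosuccinimide (1.1 equiv), PhSeCl (5 mol %), CH2Cl2, rt
Reagents that add atoms: N-chlorosuccinimide (O=C1CCC(=O)N1Cl)
Why: Selenium-catalysed ene-type allylic chlorination should shift the 1,1-disubstituted alkene into the former methyl group, because the elimination avoids the oxygen-bearing carbon, giving the 2-substituted allyl chloride.

Step 7
Reactants: 5 4-{[(tert-butyldimethylsilyl)oxy]methyl}-5-oxo-2,5-dihydrofuran-3-carbaldehyde; 10 2-(trimethylsilyl)ethyl 4-(chloromethyl)-3-[(triethylsilyl)oxy]pent-4-enoate (racemic)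
Product: 12 2-(trimethylsilyl)ethyl (6S)-6-(4-{[(tert-butyldimethylsilyl)oxy]methyl}-5-oxo-2,5-dihydrofuran-3-yl)-6-hydroxy-4-methylidene-3-[(triethylsilyl)oxy]hexanoate (C3 epimers), via trimethylsilyl ether 11 (not isolated)
Conditions: CrCl2 (10 mol %), chiral tridentate carbazole bis(oxazoline) ligand (12 mol %, antipode chosen for Si-face addition), Mn powder (2 equiv), Me3SiCl (1.5 equiv), iPr2NEt (30 mol %), THF, rt; then citric acid, MeOH, 0 °C
Reagents that add atoms: none
Why: In this catalytic asymmetric Nozaki–Hiyama–Kishi allylation the allylchromium from 10 should add through a closed six-membered transition state to the Si face of the aldehyde under ligand control, setting C8 as S, and the silyl ether formed for chromium turnover is cleaved on work-up.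

Step 8
Reactants: 12 2-(trimethylsilyl)ethyl (6S)-6-(4-{[(tert-butyldimethylsilyl)oxy]methyl}-5-oxo-2,5-dihydrofuran-3-yl)-6-hydroxy-4-methylidene-3-[(triethylsilyl)oxy]hexanoate (C3 epimers)
Product: 13 2-(trimethylsilyl)ethyl (6S)-6-(4-{[(tert-butyldimethylsilyl)oxy]methyl}-5-oxo-2,5-dihydrofuran-3-yl)-6-{[(2E)-2-methylbut-2-enoyl]oxy}-4-methylidene-3-[(triethylsilyl)oxy]hexanoate (C3 epimers)
Conditions: tigloyl chloride (1.5 equiv), pyridine, DMAP (10 mol %), CH2Cl2, 0 °C to rt
Reagents that add atoms: tigloyl chloride (C/C=C(\C)C(Cl)=O)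
Why: DMAP-catalysed acylation of the secondary allylic alcohol installs the tiglate with retention at C8; pyridine in place of a trialkylamine avoids vinylketene formation and deconjugation of the acyl group.

Step 9
Reactants: 13 2-(trimethylsilyl)ethyl (6S)-6-(4-{[(tert-butyldimethylsilyl)oxy]methyl}-5-oxo-2,5-dihydrofuran-3-yl)-6-{[(2E)-2-methylbut-2-enoyl]oxy}-4-methylidene-3-[(triethylsilyl)oxy]hexanoate (C3 epimers); 7 methacrolein
Product: 16 2-(trimethylsilyl)ethyl (6S)-6-[(2S)-4-{[(tert-butyldimethylsilyl)oxy]methyl}-2-(1-hydroxy-2-methylprop-2-en-1-yl)-5-oxo-2,5-dihydrofuran-3-yl]-6-{[(2E)-2-methylbut-2-enoyl]oxy}-4-methylidene-3-[(triethylsilyl)oxy]hexanoate (epimers at the carbinol carbon and at C3), via 2-silyloxyfuran 14 (not isolated), via trichlorosilyl ether 15 (not isolated)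
Conditions: (a) TBSOTf (1.2 equiv), Et3N, CH2Cl2, 0 °C, pentane filtration; (b) 7 (1.5 equiv), SiCl4 (1.2 equiv), chiral 2,2'-binaphthyldiamine-derived bisphosphoramide (5 mol %, antipode chosen for 6S), iPr2NEt (10 mol %), CH2Cl2, −78 °C; (c) aqueous work-up
Reagents that add atoms: none
Why: Soft enolisation at C6 gives the 2-silyloxyfuran, whose γ-carbon should add 1,2 to the enal bound to the chiral Lewis-base-activated silicon cation (catalytic enantioselective vinylogous Mukaiyama aldol); the catalyst fixes the aldehyde face and the strongly preferred relative topicity relays this to C6 (S), while the C5 carbinol centre need not be uniform.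

Step 10
Reactants: 16 2-(trimethylsilyl)ethyl (6S)-6-[(2S)-4-{[(tert-butyldimethylsilyl)oxy]methyl}-2-(1-hydroxy-2-methylprop-2-en-1-yl)-5-oxo-2,5-dihydrofuran-3-yl]-6-{[(2E)-2-methylbut-2-enoyl]oxy}-4-methylidene-3-[(triethylsilyl)oxy]hexanoate
Product: 17 2-(trimethylsilyl)ethyl (6S)-6-[(2S)-4-{[(tert-butyldimethylsilyl)oxy]methyl}-2-{1-[(methoxycarbonyl)oxy]-2-methylprop-2-en-1-yl}-5-oxo-2,5-dihydrofuran-3-yl]-6-{[(2E)-2-methylbut-2-enoyl]oxy}-4-methylidene-3-[(triethylsilyl)oxy]hexanoate
Conditions: ClCO2Me, pyridine, CH2Cl2, 0 °C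
Reagents that add atoms: methyl chloroformate (COC(Cl)=O)
Why: O-acylation of the secondary allylic alcohol to the methyl carbonate under weakly basic conditions should avoid β-elimination toward a γ-alkylidene butenolide.

Step 11
Reactants: 17 the C5 methyl carbonate described in step 10
Product: 18 2-(trimethylsilyl)ethyl (6S)-6-[(2S)-4-{[(tert-butyldimethylsilyl)oxy]methyl}-2-{1-[(methoxycarbonyl)oxy]-2-methylprop-2-en-1-yl}-5-oxo-2,5-dihydrofuran-3-yl]-3-hydroxy-6-{[(2E)-2-methylbut-2-enoyl]oxy}-4-methylidenehexanoate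
Conditions: HF·pyridine, pyridine, THF, 0 °C
Reagents that add atoms: none
Why: Buffered fluoride should remove the secondary triethylsilyl ether faster than the tert-butyldimethylsilyl ether (selective desilylation), freeing the C1 hydroxyl.

Step 12
Reactants: 18 the C1 alcohol described in step 11
Product: 19 2-(trimethylsilyl)ethyl (6S)-6-[(2S)-4-{[(tert-butyldimethylsilyl)oxy]methyl}-2-{1-[(methoxycarbonyl)oxy]-2-methylprop-2-en-1-yl}-5-oxo-2,5-dihydrofuran-3-yl]-6-{[(2E)-2-methylbut-2-enoyl]oxy}-4-methylidene-3-oxohexanoate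
Conditions: Dess–Martin periodinane, CH2Cl2, 0 °C to rt
Reagents that add atoms: none
Why: Dess–Martin oxidation of the allylic β-hydroxy ester should give the α'-methylene β-keto ester without touching carbonate, esters, silyl ether or alkenes, and it removes the C1 stereocentre.

Step 13
Reactants: 19 the β-keto ester allylic carbonate described in step 12 (C5 epimers)
Product: 20 2-(trimethylsilyl)ethyl (4E,6R,8S)-13-[(tert-butyldimethylsilyl)oxy]-1-oxo-8-[(2E)-2-methylbut-2-enoyloxy]germacra-4,7(11),10(14)-trien-12,6-olide-2-carboxylate (C2 epimers)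
Conditions: Pd2(dba)3·CHCl3 (dba = dibenzylideneacetone, 5 mol %), Ph2PCH2CH2PPh2 (12 mol %), THF, 55 °C, 19 added by syringe pump to a final 0.002 M
Reagents that add atoms: none
Why: Zerovalent palladium ionises the allylic carbonate of either C5 epimer with loss of CO2 and methoxide, the methoxide deprotonates the β-keto ester, and the stabilised C2 enolate attacks the η3-allyl at its CH2 terminus C3 (intramolecular Tsuji–Trost allylic alkylation, the reaction type used for carbocyclic macrocyclisations of β-keto esters). The ten-membered carbocycle closes with the whole allyl unit inside the ring (attack at the distal terminus, endo mode), in competition with 8-exo closure at C5, which is disfavoured because C5 is secondary and flanked by the branched C6 and the C4 methyl group. No controlled stereocentre is created: C2 forms as a mixture and is removed in step 14, while the C4=C5 geometry should be E because the syn η3-allyl (C6 cis to C15, trans to C3) is expected to be the more stable and faster-cyclising of the isomers that interconvert through η1 forms (Curtin–Hammett funnel for both C5 epimers). The step needs ionisation of the carbonate in preference to the allylic tiglate (a far better leaving group on an unhindered 1,1-disubstituted alkene versus an ester on a tetrasubstituted electron-poor alkene), C- over O-alkylation (soft β-keto ester enolate, O-allylation reversible), and ring closure ahead of oligomerisation and of β-elimination toward C6 (high dilution and base-free conditions in which the only base is the enolate itself).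

Step 14
Reactants: 20 the macrocyclic β-keto ester described in step 13
Product: 22 (4E,6R,8S)-13-hydroxy-1-oxo-8-[(2E)-2-methylbut-2-enoyloxy]germacra-4,7(11),10(14)-trien-12,6-olide, via β-keto acid 21 (not isolated)
Conditions: Bu4NF (3 equiv), AcOH (3 equiv), THF, 0 °C to 40 °C
Reagents that add atoms: none
Why: Fluoride should cleave the 2-(trimethylsilyl)ethyl ester by β-elimination and the primary silyl ether, and the β-keto acid decarboxylates on gentle warming (fluoride-induced deprotection and decarboxylation), which erases C2; acetic acid buffering protects the acidic C6–H.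

Step 15
Reactants: 22 (4E,6R,8S)-13-hydroxy-1-oxo-8-[(2E)-2-methylbut-2-enoyloxy]germacra-4,7(11),10(14)-trien-12,6-olide
Product: 23 (4E,6R,8S)-13-acetoxy-1-oxo-8-[(2E)-2-methylbut-2-enoyloxy]germacra-4,7(11),10(14)-trien-12,6-olide
Conditions: Ac2O, pyridine, DMAP (5 mol %), CH2Cl2, 0 °C
Reagents that add atoms: acetic anhydride (CC(=O)OC(C)=O)
Why: Acetylation of the only free (primary) hydroxyl under mild amine catalysis; the acetate is added only after the palladium step, where an allylic acetate on C13 could have ionised.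

Step 16
Reactants: 23 (4E,6R,8S)-13-acetoxy-1-oxo-8-[(2E)-2-methylbut-2-enoyloxy]germacra-4,7(11),10(14)-trien-12,6-olide
Product: 24 CNP0225286.1: (4R,5R,6S,8S)-13-acetoxy-4,5-epoxy-1-oxo-8-[(2E)-2-methylbut-2-enoyloxy]germacra-7(11),10(14)-dien-12,6-olide
Conditions: mCPBA (1.1 equiv), Na2HPO4, CH2Cl2, 0 °C
Reagents that add atoms: 3-chloroperoxybenzoic acid (OOC(=O)c1cccc(Cl)c1)
Why: In this Prilezhaev epoxidation C4=C5 is the only electron-rich alkene (the other three are conjugated to carbonyls), and the peracid should attack the outer face of the E-alkene held perpendicular to the ring, as in related germacranolide 4,5-epoxidations, giving the trans 4R,5R epoxide.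

Compound list
1 | but-2-yne-1,4-diol | OCC#CCO | starting material
2 | 4-[(tert-butyldimethylsilyl)oxy]but-2-yn-1-ol | CC(C)(C)[Si](C)(C)OCC#CCO | intermediate
3 | cyclic alkenylmagnesium alkoxide (1-oxa-2-magnesacyclopent-3-ene; CH2OTBS on C3; vinyl on C4) | C=CC1=C(CO[Si](C)(C)C(C)(C)C)[Mg]OC1 | intermediate
4 | 3-{[(tert-butyldimethylsilyl)oxy]methyl}-4-vinylfuran-2(5H)-one | C=CC1=C(CO[Si](C)(C)C(C)(C)C)C(=O)OC1 | intermediate
5 | 4-{[(tert-butyldimethylsilyl)oxy]methyl}-5-oxo-2,5-dihydrofuran-3-carbaldehyde | O=CC1=C(CO[Si](C)(C)C(C)(C)C)C(=O)OC1 | intermediate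
6 | 2-(trimethylsilyl)ethyl acetate | CC(=O)OCC[Si](C)(C)C | starting material
7 | methacrolein (2-methylprop-2-enal) | C=C(C)C=O | starting material
8 | 2-(trimethylsilyl)ethyl 3-hydroxy-4-methylpent-4-enoate (racemic) | C=C(C)C(O)CC(=O)OCC[Si](C)(C)C | intermediate
9 | 2-(trimethylsilyl)ethyl 4-methyl-3-[(triethylsilyl)oxy]pent-4-enoate (racemic) | C=C(C)C(O[Si](CC)(CC)CC)CC(=O)OCC[Si](C)(C)C | intermediate
10 | 2-(trimethylsilyl)ethyl 4-(chloromethyl)-3-[(triethylsilyl)oxy]pent-4-enoate (racemic) | C=C(CCl)C(O[Si](CC)(CC)CC)CC(=O)OCC[Si](C)(C)C | intermediate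
11 | trimethylsilyl ether of 12 at the C8 oxygen (8S; C1 epimers) | C=C(C[C@H](O[Si](C)(C)C)C1=C(CO[Si](C)(C)C(C)(C)C)C(=O)OC1)C(O[Si](CC)(CC)CC)CC(=O)OCC[Si](C)(C)C | intermediate
12 | (8S)-homoallylic alcohol: C8–OH, C1–OSiEt3, C13–OTBS, C6H2 butenolide, 2-(trimethylsilyl)ethyl ester (C1 epimers) | C=C(C[C@H](O)C1=C(CO[Si](C)(C)C(C)(C)C)C(=O)OC1)C(O[Si](CC)(CC)CC)CC(=O)OCC[Si](C)(C)C | intermediate
13 | (8S)-tiglate of 12 (C1 epimers) | C=C(C[C@H](OC(=O)/C(C)=C/C)C1=C(CO[Si](C)(C)C(C)(C)C)C(=O)OC1)C(O[Si](CC)(CC)CC)CC(=O)OCC[Si](C)(C)C | intermediate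
14 | 2-[(tert-butyldimethylsilyl)oxy]furan form of 13 (furan CH is the future C6) | C=C(C[C@H](OC(=O)/C(C)=C/C)c1coc(O[Si](C)(C)C(C)(C)C)c1CO[Si](C)(C)C(C)(C)C)C(O[Si](CC)(CC)CC)CC(=O)OCC[Si](C)(C)C | intermediate
15 | trichlorosilyl ether of 16 at the C5 oxygen (6S,8S) | C=C(C[C@H](OC(=O)/C(C)=C/C)C1=C(CO[Si](C)(C)C(C)(C)C)C(=O)O[C@@H]1C(O[Si](Cl)(Cl)Cl)C(C)=C)C(O[Si](CC)(CC)CC)CC(=O)OCC[Si](C)(C)C | intermediate
16 | vinylogous aldol adduct (6S,8S): C5–OH with isopropenyl, C1–OSiEt3 (C5 and C1 epimers) | C=C(C[C@H](OC(=O)/C(C)=C/C)C1=C(CO[Si](C)(C)C(C)(C)C)C(=O)O[C@@H]1C(O)C(C)=C)C(O[Si](CC)(CC)CC)CC(=O)OCC[Si](C)(C)C | intermediate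
17 | C5 methyl carbonate of 16 (6S,8S) | C=C(C[C@H](OC(=O)/C(C)=C/C)C1=C(CO[Si](C)(C)C(C)(C)C)C(=O)O[C@@H]1C(OC(=O)OC)C(C)=C)C(O[Si](CC)(CC)CC)CC(=O)OCC[Si](C)(C)C | intermediate
18 | C1 alcohol from 17 (6S,8S) | C=C(C[C@H](OC(=O)/C(C)=C/C)C1=C(CO[Si](C)(C)C(C)(C)C)C(=O)O[C@@H]1C(OC(=O)OC)C(C)=C)C(O)CC(=O)OCC[Si](C)(C)C | intermediate
19 | α'-methylene β-keto ester with C5 allylic carbonate (6S,8S; C5 epimers) | C=C(C[C@H](OC(=O)/C(C)=C/C)C1=C(CO[Si](C)(C)C(C)(C)C)C(=O)O[C@@H]1C(OC(=O)OC)C(C)=C)C(=O)CC(=O)OCC[Si](C)(C)C | intermediate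
20 | ten-membered (4E,6R,8S)-trienolide with C2 2-(trimethylsilyl)ethyl ester, 13-OTBS, 8-tiglate (C2 epimers) | C=C1C[C@H](OC(=O)/C(C)=C/C)C2=C(CO[Si](C)(C)C(C)(C)C)C(=O)O[C@@H]2/C=C(\C)CC(C(=O)OCC[Si](C)(C)C)C1=O | intermediate
21 | β-keto acid (C2 carboxylic acid, 13-OH; 4E,6R,8S) | C=C1C[C@H](OC(=O)/C(C)=C/C)C2=C(CO)C(=O)O[C@@H]2/C=C(\C)CC(C(=O)O)C1=O | intermediate
22 | (4E,6R,8S)-13-hydroxy-1-oxo-8-tigloyloxygermacra-4,7(11),10(14)-trien-12,6-olide | C=C1C[C@H](OC(=O)/C(C)=C/C)C2=C(CO)C(=O)O[C@@H]2/C=C(\C)CCC1=O | intermediate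
23 | (4E,6R,8S)-13-acetoxy-1-oxo-8-tigloyloxygermacra-4,7(11),10(14)-trien-12,6-olide | C=C1C[C@H](OC(=O)/C(C)=C/C)C2=C(COC(C)=O)C(=O)O[C@@H]2/C=C(\C)CCC1=O | intermediate
24 | CNP0225286.1, (4R,5R,6S,8S)-13-acetoxy-4,5-epoxy-1-oxo-8-tigloyloxygermacra-7(11),10(14)-dien-12,6-olide | C=C1C[C@H](OC(=O)/C(C)=C/C)C2=C(COC(C)=O)C(=O)O[C@@H]2[C@H]2O[C@]2(C)CCC1=O | target

Total steps: 16. Longest linear sequence: 13 (steps 1–3, then 7–16; the branch of steps 4–6 joins at step 7).

Steps most likely to fail
Step 13. The allylpalladium intermediate may lose the acidic C6 proton (β-elimination toward a γ-alkylidene butenolide), close through the anti allyl to the Z ring alkene or at C5 to the eight-membered ring, or oligomerise. The fallback fixes the alkene geometry before ring closure and avoids any η3 species: it sets out from 16, which with SOCl2 and 2,6-di-tert-butyl-4-methylpyridine in Et2O should undergo allylic transposition with internal return to the (E)-primary allylic chloride F1; HF·pyridine then frees the C1 alcohol F2, Dess–Martin oxidation gives the β-keto ester chloride F3, and Cs2CO3 with NaI (cat.) in MeCN at high dilution closes the ring by intramolecular C-alkylation, returning to the route at 20.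
Step 9. Facial control at the furan carbon may erode on this hindered 3,4-disubstituted silyloxyfuran, the enal may be attacked 1,4, or the Lewis acid may ionise the C8 or C13 oxygen substituents. The fallback drops the silyl dienolate and the Lewis acid: it sets out from 13 and uses a direct vinylogous aldol addition to 7 under a bifunctional chiral tertiary amine–squaramide (Brønsted base plus hydrogen-bond donor), which ion-pairs with the furanolate and so controls the C6 face itself instead of relaying it from the aldehyde face; it returns at 16 and makes no new compound (F0), and any C6 epimer remains separable because C8 makes it a diastereomer.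
Step 16. The peracid may attack the other face of C4=C5 if the ring prefers the other planar-chiral conformer, or oxidation may spread to other sites. The fallback replaces substrate control by reagent control: it sets out from 23 and uses the Shi epoxidation (fructose-derived chiral ketone or its enantiomer, KHSO5 as 2KHSO5·KHSO4·K2SO4, buffered at pH 8, MeCN/dimethoxymethane, 0 °C), in which the chiral dioxirane selects the alkene face through its spiro transition state; it returns at 24 and makes no new compound (F0).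

Further compounds
F1 | step 13 | (E)-primary allylic chloride from 16: C3–Cl, E C4=C5, C1–OSiEt3 (6R,8S) | C=C(C[C@H](OC(=O)/C(C)=C/C)C1=C(CO[Si](C)(C)C(C)(C)C)C(=O)O[C@@H]1/C=C(\C)CCl)C(O[Si](CC)(CC)CC)CC(=O)OCC[Si](C)(C)C
F2 | step 13 | C1 alcohol of F1 | C=C(C[C@H](OC(=O)/C(C)=C/C)C1=C(CO[Si](C)(C)C(C)(C)C)C(=O)O[C@@H]1/C=C(\C)CCl)C(O)CC(=O)OCC[Si](C)(C)C
F3 | step 13 | β-keto ester allylic chloride | C=C(C[C@H](OC(=O)/C(C)=C/C)C1=C(CO[Si](C)(C)C(C)(C)C)C(=O)O[C@@H]1/C=C(\C)CCl)C(=O)CC(=O)OCC[Si](C)(C)C
F0 | step 9 | none | none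
F0 | step 16 | none | none
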